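## Structural features

The target is a guai-4-en-3-one: a 2-methylcyclopent-2-enone (ring A, C1–C5) fused along C1–C5 to a cycloheptane (ring B, C1 and C5–C10). Ring B carries two pairs of adjacent stereocentres, separated by the methylenes C6 and C9: C7 (bearing the 2-acetoxyprop-2-yl carbon C11) next to C8 (methacrylate), and C10 (methyl) next to the ring-fusion methine C1. The configuration is 1R,7S,8R,10S. C11, O8 and the C10 methyl lie on one face of ring B and the C1–C2 bond on the other, so H-1 is anti to H-10, and C7/C8 form a syn-aldol array when read along C11–C7–C8–C9. Fragile points are the methacrylate (radical and Michael acceptor, polymerisable), the hindered tertiary acetate (eliminates under acid), and C1–H (γ to the enone, epimerisable through the extended enolate). The 8,11-diol must also take two different acyl groups. The real difficulty is closing the seven-membered ring while fixing C1 and C10 relative to the remote C7/C8 pair. The key step exploits the C1–C10 bond: with the ring-A alkene moved to C1=C2 and a hydroxyl on C5, C1 is an enone β-carbon, so a C10 radical released from a carboxyl group can close ring B onto it. Loss of the C5 hydroxyl then restores the C4=C5 enone.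

## Logic of the disconnections

**26 ⇒ 25 ⇒ 24.** The acyl–oxygen bonds at O11 and then O8 are cut. The methacrylate cannot pass through a radical step or strong base, so both esters go on last, the secondary one first. This leaves the free diol 24. The forward steps must acylate O8 selectively and then force a hindered tertiary hydroxyl without harming the methacrylate.

**24 ⇒ 23 ⇒ 22.** The two Si–O bonds are cut and the C4=C5 alkene is traced back to a C5 hydroxyl. In 22 that hydroxyl is β to the C3 ketone, so it leaves by enolisation toward C4 (E1cB); a tertiary alcohol of this kind is not a sound substrate for a sulfonylation–elimination sequence. The forward step must dehydrate only toward C4 and leave C1 as formed.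

**22 ⇒ 21 (key).** The C1–C10 bond is cut to a C10 radical and a C1=C2 enone. This opens ring B and removes two stereocentres. The carboxyl carbon of 21 is stereogenic but irrelevant, so it is carried as an epimer mixture and not drawn with one configuration. The forward step needs the 5R configuration in 21, because the tether reaches only one enone face. Relying on later equilibration of C1 would not rescue the 5S epimer, since its C10 selectivity is not secured.

**21 ⇒ 19 + 20 ⇒ 17.** The acyl–O bond to 20 is cut and the carboxyl is traced to a vinyl group. An ester at this carbon would sit γ to O8 (lactonisation) and would not survive methyl Grignard or butyllithium; a terminal alkene is inert to all earlier steps. The forward ozonolysis must distinguish the vinyl group from the enone alkene.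

**17 ⇒ 16 ⇒ 14.** The C4–C5 bond of ring A is cut (Piancatelli retron), then the furan–carbinol C–C bond. Ring A becomes a 2-alkylfuran. The forward step needs water to add at the alkyl-substituted furan carbon. The diol must be masked by a group that survives butyllithium and hot aqueous Lewis acid: a ketal would hydrolyse, and a free diol would capture the furyl cation intramolecularly. C5 forms without control and the epimers must be separated.

**14 ⇒ 13 ⇒ 11 ⇒ 10.** The Si–O bonds, the two C11–CH3 bonds and the ester C–O bond are cut in turn. The tertiary carbinol becomes the acyl carbon of an aldol adduct. The methyl additions must not cause retro-aldol or epimerise C7.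

**10 ⇒ 4 + 8.** The C7–C8 bond is cut. The auxiliary-controlled syn-aldol sets both stereocentres in one step.

**4 ⇒ 1 + 2; 8 ⇒ 5 + 6.** The N-acyl bond and the C10–vinyl bond are cut, down to commercial materials.

## Other disconnections considered

**Alternative 1:** The cut is a skeletal reorganisation: C1–C5 is formed and C5–C10 broken. In the forward step the cross-conjugated cyclohexadienone A2 is irradiated in acetic acid and gives the 10-acetoxy hydroazulenone carbonate A1.
- In its favour: one step builds the 5–7 skeleton, the enone in its final position and C1, with C1 fixed relative to C10 by the cyclopropyl-cation mechanism. On these points it is better than the chosen plan, which needs a dehydration and loses the unwanted C5 epimer of 17.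
- Against it: A2 needs a quaternary C10 set during dearomatisation under control of the remote C7/C8 pair. A1 carries an acetate at C10 with the methyl cis to C2, the opposite face to the target. The acetate must therefore be exchanged for hydrogen with net inversion, in practice by elimination and a face-selective hydrogenation beside a tetrasubstituted enone.
- Comparison: the chosen plan installs C10–H directly and rests on transition-state control; A1 has a secure C1/C10 relationship, but the wrong one. Step economy after the key step favours the chosen plan; the photochemical step itself is its equal in bond-forming power.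

**Alternative 2:** The cuts are C6–C7 and C9–C10. In the forward step the rhodium carbenoid from diazo ester A5 (Rh2(OAc)4, divalent rhodium) cyclopropanates the exocyclic methylene of diene A4, and the cis-divinylcyclopropane undergoes Cope rearrangement to A3.
- In its favour: it is convergent and makes two C–C bonds and ring B in one step. On convergence it is better than the chosen linear sequence.
- Against it: A3 has its alkene at C1=C5, C3 as a silyl ether, C8 as an enol ether and C7 as an ester. C7 and C8 still have to be set (ketone reduction and control of an epimerisable C7, cis to each other and correct relative to C10). C1 would arise later by protonation of a dienolate, so it rests on the thermodynamic preference that the chosen plan needs only as a safeguard. C10 depends on which methylene face the carbenoid takes, guided only by the C4 methyl of A4.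
- Comparison: more oxidation-level and protecting-group adjustments are needed to reach 24, so the route is longer overall.

**Alternative 3:** The cut is C1–C2. In the forward step a monovalent gold complex (Ph3PAuNTf2) induces a 1,2-pivalate shift in enyne pivalate A7, and the pentadienyl cation closes to cyclopentenone A6.
- In its favour: the enone is formed directly, with no C5 stereocentre and no dehydration; on this it is better than the chosen plan. A6 differs from 23 only in the diol protecting group, so the end game is equal.
- Against it: the substituted cycloheptene with C7, C8 and C10 must already exist, so the ring-B problem moves to another step. The tertiary propargylic pivalate must be stereodefined or C1 left to the ring's facial bias. Tertiary propargylic esters can also divert through 1,3-acyloxy shift to allenes.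
- Comparison: it is mechanistically elegant, but the route to A7 is likely longer than the route to 21.

Key step: step 11

Assumption: C10 is carried as a mixture of epimers in 8, 10–19 and 21, because step 11 makes it planar; the SMILES leave it open.
Assumption: the 1R configuration (H-1 anti to H-10) is taken to be the more stable one in the 4-en-3-one, so the base in step 12 should not erode it.

## Route

Step 1
Reactants: 1 3-(furan-2-yl)propanoic acid; 2 (S)-4-benzyl-1,3-oxazolidin-2-one
Product: 4 (S)-4-benzyl-3-[3-(furan-2-yl)propanoyl]-1,3-oxazolidin-2-one, via mixed pivalic anhydride 3 (not isolated)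
Conditions: PivCl, Et3N, THF, −20 °C; then 2, LiCl, −20 °C → rt
Reagents that add atoms: none
Why: N-acylation of the oxazolidinone through a mixed anhydride, which is attacked at the less hindered acyl carbon; the furan is inert to these mildly basic conditions.

Step 2
Reactants: 5 (E)-but-2-enal; 6 vinylmagnesium bromide
Product: 8 (±)-3-methylpent-4-enal, via silyl enol ether 7 (not isolated)
Conditions: CuBr·SMe2 (10 mol %), TMSCl, THF, −78 °C; then 1 M HCl, 0 °C
Reagents that add atoms: none
Why: Copper-catalysed, chlorosilane-accelerated conjugate addition of a Grignard reagent to an enal; trapping as the silyl enol ether suppresses 1,2-addition and self-aldol. The racemic centre (future C10) is of no consequence.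

Step 3
Reactants: 4 (S)-4-benzyl-3-[3-(furan-2-yl)propanoyl]-1,3-oxazolidin-2-one; 8 (±)-3-methylpent-4-enal
Product: 10 (4S)-4-benzyl-3-[(2S,3R)-2-(furan-2-ylmethyl)-3-hydroxy-5-methylhept-6-enoyl]-1,3-oxazolidin-2-one, via Z-boron enolate 9 (not isolated)
Conditions: Bu2BOTf, i-Pr2NEt, CH2Cl2, 0 → −78 °C; 8, −78 → 0 °C; then pH 7 buffer, MeOH, H2O2, 0 °C
Reagents that add atoms: none
Why: Evans syn-aldol: the Z-dibutylboron enolate reacts through a closed chair transition state on the face away from the benzyl group, which sets C7 (S) and C8 (R) together. The remote methyl centre of 8 exerts no useful control, so 10 should form as a pair of C10 epimers.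

Step 4
Reactants: 10 (4S)-4-benzyl-3-[(2S,3R)-2-(furan-2-ylmethyl)-3-hydroxy-5-methylhept-6-enoyl]-1,3-oxazolidin-2-one
Product: 11 methyl (2S,3R)-2-(furan-2-ylmethyl)-3-hydroxy-5-methylhept-6-enoate
Conditions: MeMgBr, MeOH/CH2Cl2 (MeOMgBr formed in the flask), 0 °C
Reagents that add atoms: methanol, CO
Why: Magnesium methoxide transesterification at the exocyclic imide carbonyl, assisted by chelation to the β-hydroxyl; it is mild enough to avoid retro-aldol and epimerisation at C7, and the auxiliary 2 is recovered.

Step 5
Reactants: 11 methyl (2S,3R)-2-(furan-2-ylmethyl)-3-hydroxy-5-methylhept-6-enoate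
Product: 13 (3S,4R)-3-(furan-2-ylmethyl)-2,6-dimethyloct-7-ene-2,4-diol, via methyl ketone 12 (not isolated)
Conditions: MeMgBr (5 equiv), THF, 0 °C → rt; aq. NH4Cl
Reagents that add atoms: methylmagnesium bromide, C[Mg]Br
Why: Double Grignard addition to the ester builds the C11 dimethylcarbinol; the C8 magnesium alkoxide formed first disfavours enolisation of the ester and of 12. No stereocentre is created.

Step 6
Reactants: 13 (3S,4R)-3-(furan-2-ylmethyl)-2,6-dimethyloct-7-ene-2,4-diol
Product: 14 (5S,6R)-2,2-di-tert-butyl-5-(furan-2-ylmethyl)-4,4-dimethyl-6-(2-methylbut-3-en-1-yl)-1,3,2-dioxasilinane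
Conditions: t-Bu2Si(OTf)2, 2,6-lutidine, CH2Cl2, 0 °C → rt
Reagents that add atoms: di-tert-butylsilyl bis(trifluoromethanesulfonate), CC(C)(C)[Si](OS(=O)(=O)C(F)(F)F)(OS(=O)(=O)C(F)(F)F)C(C)(C)C
Why: Silylene formation on the 1,3-diol. This ring is chosen because it should survive butyllithium, hot aqueous Lewis acid, ozone and the cathode, whereas a ketal would hydrolyse in step 8 and a free diol would trap the furyl cation. It also holds C6 and C9 gauche for step 11.

Step 7
Reactants: 14 (5S,6R)-2,2-di-tert-butyl-5-(furan-2-ylmethyl)-4,4-dimethyl-6-(2-methylbut-3-en-1-yl)-1,3,2-dioxasilinane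
Product: 16 1-(5-{[(5S,6R)-2,2-di-tert-butyl-4,4-dimethyl-6-(2-methylbut-3-en-1-yl)-1,3,2-dioxasilinan-5-yl]methyl}furan-2-yl)ethan-1-ol, via 5-lithiofuran 15 (not isolated)
Conditions: n-BuLi, TMEDA, THF, −78 → 0 °C; MeCHO, −78 °C; aq. NH4Cl
Reagents that add atoms: acetaldehyde, CC=O
Why: α-Lithiation of a 2-alkylfuran at its free 5-position and addition to an aldehyde. The carbinol configuration is irrelevant because this carbon ionises in step 8.

Step 8
Reactants: 16 1-(5-{[(5S,6R)-2,2-di-tert-butyl-4,4-dimethyl-6-(2-methylbut-3-en-1-yl)-1,3,2-dioxasilinan-5-yl]methyl}furan-2-yl)ethan-1-ol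
Product: 17 (4R,5S)-4-{[(5S,6R)-2,2-di-tert-butyl-4,4-dimethyl-6-(2-methylbut-3-en-1-yl)-1,3,2-dioxasilinan-5-yl]methyl}-4-hydroxy-5-methylcyclopent-2-en-1-one
Conditions: ZnCl2, dioxane/H2O, reflux, pH ≈ 6
Reagents that add atoms: water, O
Why: Piancatelli rearrangement: ionisation of the furylcarbinol, addition of water at the alkyl-bearing furan carbon, ring opening and conrotatory 4π closure give the 4-hydroxycyclopentenone with hydroxyl and methyl trans; the zinc chloride protocol is the one established for 5-alkylated furylcarbinols. The carbinol carbon (guaiane C5) should form as two epimers in comparable amounts; they are separated by chromatography and the 4R,5S isomer (guaiane 5R) is carried on.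

Step 9
Reactants: 17 (4R,5S)-4-{[(5S,6R)-2,2-di-tert-butyl-4,4-dimethyl-6-(2-methylbut-3-en-1-yl)-1,3,2-dioxasilinan-5-yl]methyl}-4-hydroxy-5-methylcyclopent-2-en-1-one
Product: 19 the 2-methylpropanoic acid obtained from 17 by turning CH=CH2 into CO2H (all other centres as in 17), via aldehyde 18 (not isolated)
Conditions: O3, CH2Cl2/MeOH, −78 °C, Sudan Red 7B endpoint; Me2S; then NaClO2, NaH2PO4, 2-methylbut-2-ene, t-BuOH/H2O, 0 °C → rt
Reagents that add atoms: ozone, [O-][O+]=O; sodium chlorite, [Na+].[O-]Cl=O
Why: Ozonolysis of the electron-rich monosubstituted alkene should outrun attack on the electron-poor enone alkene, with the dye marking the endpoint. Pinnick oxidation then converts the aldehyde to the acid without touching the enone or the tertiary alcohol.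

Step 10
Reactants: 19 the carboxylic acid from step 9; 20 N-hydroxyphthalimide
Product: 21 1,3-dioxoisoindolin-2-yl ester of 19 (redox-active ester; ring-A centres 4R,5S in cyclopentenone numbering, dioxasilinane centres as in 17)
Conditions: DIC, DMAP (10 mol %), CH2Cl2, 0 °C → rt
Reagents that add atoms: none
Why: Carbodiimide (Steglich-type) esterification; the tertiary C5 hydroxyl is too hindered to compete.

Step 11
Reactants: 21 the N-acyloxyphthalimide from step 10
Product: 22 (1R,4S,5R,7S,8R,10S)-8,11-[(di-tert-butylsilanediyl)bis(oxy)]-5-hydroxyguaian-3-one (guaiane numbering; H-1 cis to the 5-hydroxyl)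
Conditions: undivided cell, reticulated vitreous carbon cathode, Zn anode, LiClO4 (0.1 M), (CF3)2CHOH (3 equiv), MeCN, 5 mM, low constant current to about 2.5 F/mol, 20 °C
Reagents that add atoms: none
Why: One-electron reduction of the phthalimide ester at the carbon cathode (expected near −1.3 V against SCE, well positive of the enone) gives a radical anion that loses phthalimide anion and carbon dioxide, so both C10 epimers of 21 deliver the same planar secondary radical. This nucleophilic radical adds to C1, the enone β-carbon, and the resulting C2 α-keto radical is reduced to the enolate and protonated by the fluoro alcohol; the closest known reaction type is the reductive decarboxylative Giese addition of N-acyloxyphthalimides to enones, here intramolecular. Ring B closes in the 7-exo-trig mode. C1 is controlled by C5: the tether leaves C5 through C6, so the radical can reach only the enone face that carries C6, which gives the cis ring fusion and 1R from the 5R epimer. C10 is controlled by the transition-state conformation: in a twist-chair with the cis-fused dioxasilinane quasi-equatorial and ring A on the opposite face, the radical methyl turns away from ring A, which places H-10 anti to H-1 and the methyl cis to O8 (10S). The step needs reduction of the ester before the enone, secured by the gap in potentials and the low current, and ring closure ahead of hydrogen abstraction, secured by dilution, a poor hydrogen-donor solvent and the silylene ring that holds C6 and C9 gauche. Attack at C1 and not C2 follows from the polarity match and the exo mode.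

Step 12
Reactants: 22 (1R,4S,5R,7S,8R,10S)-8,11-[(di-tert-butylsilanediyl)bis(oxy)]-5-hydroxyguaian-3-one
Product: 23 (1R,7S,8R,10S)-8,11-[(di-tert-butylsilanediyl)bis(oxy)]guai-4-en-3-one
Conditions: NaOMe (0.3 equiv), MeOH, 0 °C → rt
Reagents that add atoms: none
Why: E1cB dehydration of the β-ketol through the C4 enolate gives the conjugated tetrasubstituted enone; any retro-aldol opening can re-close only to the same ring, because the alternative aldol would need a bridgehead alkene. C1 is expected to stay 1R (second assumption), and partial loss of the silylene here is harmless.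

Step 13
Reactants: 23 (1R,7S,8R,10S)-8,11-[(di-tert-butylsilanediyl)bis(oxy)]guai-4-en-3-one
Product: 24 (1R,7S,8R,10S)-8,11-dihydroxyguai-4-en-3-one
Conditions: HF·pyridine, THF, 0 °C → rt
Reagents that add atoms: none
Why: Fluoride cleavage of the silylene under mildly acidic conditions that should leave the tertiary alcohol and the γ-epimerisable C1 untouched.

Step 14
Reactants: 24 (1R,7S,8R,10S)-8,11-dihydroxyguai-4-en-3-one
Product: 25 (1R,7S,8R,10S)-11-hydroxy-8-(methacryloyloxy)guai-4-en-3-one
Conditions: methacryloyl chloride, Et3N, DMAP (5 mol %), CH2Cl2, −20 → 0 °C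
Reagents that add atoms: methacryloyl chloride, C=C(C)C(Cl)=O
Why: Acylation of the secondary hydroxyl; the tertiary C11 hydroxyl does not react with an acid chloride under these cold conditions.

Step 15
Reactants: 25 (1R,7S,8R,10S)-11-hydroxy-8-(methacryloyloxy)guai-4-en-3-one
Product: 26 (1R,7S,8R,10S)-11-acetoxy-8-(methacryloyloxy)guai-4-en-3-one (CNP0318307.1)
Conditions: Ac2O, DMAP, Et3N, CH2Cl2, 35 °C
Reagents that add atoms: acetic anhydride, CC(=O)OC(C)=O
Why: DMAP-catalysed acylation of the tertiary alcohol. O8 is already esterified, so no selectivity is required, and migration of the methacrylate to the tertiary oxygen is uphill.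

## Compound list

1 | 3-(furan-2-yl)propanoic acid | OC(=O)CCc1ccco1 | starting material
2 | (S)-4-benzyl-1,3-oxazolidin-2-one | O=C1N[C@@H](Cc2ccccc2)CO1 | starting material
3 | 3-(furan-2-yl)propanoic pivalic anhydride | CC(C)(C)C(=O)OC(=O)CCc1ccco1 | intermediate
4 | (S)-4-benzyl-3-[3-(furan-2-yl)propanoyl]-1,3-oxazolidin-2-one | O=C(CCc1ccco1)N1C(=O)OC[C@@H]1Cc1ccccc1 | intermediate
5 | (E)-but-2-enal | C/C=C/C=O | starting material
6 | vinylmagnesium bromide | C=C[Mg]Br | starting material
7 | trimethyl[(3-methylpenta-1,4-dien-1-yl)oxy]silane (E/Z) | C=CC(C)C=CO[Si](C)(C)C | intermediate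
8 | (±)-3-methylpent-4-enal | C=CC(C)CC=O | intermediate
9 | Z-dibutylboron enolate of 4 | CCCCB(CCCC)O/C(N1C(=O)OC[C@@H]1Cc1ccccc1)=C\Cc1ccco1 | intermediate
10 | (4S)-4-benzyl-3-[(2S,3R)-2-(furan-2-ylmethyl)-3-hydroxy-5-methylhept-6-enoyl]-1,3-oxazolidin-2-one (both epimers at the methyl-bearing carbon) | C=CC(C)C[C@@H](O)[C@H](Cc1ccco1)C(=O)N1C(=O)OC[C@@H]1Cc1ccccc1 | intermediate
11 | methyl (2S,3R)-2-(furan-2-ylmethyl)-3-hydroxy-5-methylhept-6-enoate | C=CC(C)C[C@@H](O)[C@H](Cc1ccco1)C(=O)OC | intermediate
12 | (3S,4R)-3-(furan-2-ylmethyl)-4-hydroxy-6-methyloct-7-en-2-one | C=CC(C)C[C@@H](O)[C@H](Cc1ccco1)C(C)=O | intermediate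
13 | (3S,4R)-3-(furan-2-ylmethyl)-2,6-dimethyloct-7-ene-2,4-diol | C=CC(C)C[C@@H](O)[C@H](Cc1ccco1)C(C)(C)O | intermediate
14 | (5S,6R)-2,2-di-tert-butyl-5-(furan-2-ylmethyl)-4,4-dimethyl-6-(2-methylbut-3-en-1-yl)-1,3,2-dioxasilinane | C=CC(C)C[C@H]1O[Si](C(C)(C)C)(C(C)(C)C)OC(C)(C)[C@H]1Cc1ccco1 | intermediate
15 | 5-lithio derivative of 14 (lithium on the free furan α-carbon) | C=CC(C)C[C@H]1O[Si](C(C)(C)C)(C(C)(C)C)OC(C)(C)[C@H]1Cc1ccc([Li])o1 | intermediate
16 | 1-(5-{[(5S,6R)-2,2-di-tert-butyl-4,4-dimethyl-6-(2-methylbut-3-en-1-yl)-1,3,2-dioxasilinan-5-yl]methyl}furan-2-yl)ethan-1-ol (carbinol epimers) | C=CC(C)C[C@H]1O[Si](C(C)(C)C)(C(C)(C)C)OC(C)(C)[C@H]1Cc1ccc(C(C)O)o1 | intermediate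
17 | (4R,5S)-4-{[(5S,6R)-2,2-di-tert-butyl-4,4-dimethyl-6-(2-methylbut-3-en-1-yl)-1,3,2-dioxasilinan-5-yl]methyl}-4-hydroxy-5-methylcyclopent-2-en-1-one | C=CC(C)C[C@H]1O[Si](C(C)(C)C)(C(C)(C)C)OC(C)(C)[C@H]1C[C@@]1(O)C=CC(=O)[C@H]1C | intermediate
18 | aldehyde from 17 (CH=CH2 replaced by CHO) | CC(C=O)C[C@H]1O[Si](C(C)(C)C)(C(C)(C)C)OC(C)(C)[C@H]1C[C@@]1(O)C=CC(=O)[C@H]1C | intermediate
19 | carboxylic acid from 17 (CH=CH2 replaced by CO2H) | CC(C[C@H]1O[Si](C(C)(C)C)(C(C)(C)C)OC(C)(C)[C@H]1C[C@@]1(O)C=CC(=O)[C@H]1C)C(=O)O | intermediate
20 | N-hydroxyphthalimide | O=C1c2ccccc2C(=O)N1O | starting material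
21 | 1,3-dioxoisoindolin-2-yl ester of 19 (key-step precursor) | CC(C[C@H]1O[Si](C(C)(C)C)(C(C)(C)C)OC(C)(C)[C@H]1C[C@@]1(O)C=CC(=O)[C@H]1C)C(=O)ON1C(=O)c2ccccc2C1=O | intermediate
22 | (1R,4S,5R,7S,8R,10S)-8,11-[(di-tert-butylsilanediyl)bis(oxy)]-5-hydroxyguaian-3-one (key-step product) | CC(C)(C)[Si]1(C(C)(C)C)O[C@@H]2C[C@H](C)[C@H]3CC(=O)[C@@H](C)[C@@]3(O)C[C@@H]2C(C)(C)O1 | intermediate
23 | (1R,7S,8R,10S)-8,11-[(di-tert-butylsilanediyl)bis(oxy)]guai-4-en-3-one | CC(C)(C)[Si]1(C(C)(C)C)O[C@@H]2C[C@H](C)[C@H]3CC(=O)C(C)=C3C[C@@H]2C(C)(C)O1 | intermediate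
24 | (1R,7S,8R,10S)-8,11-dihydroxyguai-4-en-3-one | O[C@@H]1C[C@H](C)[C@H]2CC(=O)C(C)=C2C[C@@H]1C(C)(C)O | intermediate
25 | (1R,7S,8R,10S)-11-hydroxy-8-(methacryloyloxy)guai-4-en-3-one | C=C(C)C(=O)O[C@@H]1C[C@H](C)[C@H]2CC(=O)C(C)=C2C[C@@H]1C(C)(C)O | intermediate
26 | (1R,7S,8R,10S)-11-acetoxy-8-(methacryloyloxy)guai-4-en-3-one | C=C(C)C(=O)O[C@@H]1C[C@H](C)[C@H]2CC(=O)C(C)=C2C[C@@H]1C(C)(C)OC(C)=O | target

## Step count and least certain steps

Total: 15 steps. Longest linear sequence: 14 steps (steps 1 and 3–15, from 1); step 2 is a one-step branch.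

**Step 11 (key step).** The most likely failure is quenching of the C10 radical, by hydrogen abstraction or further reduction, before the slow 7-exo closure, which would leave the decarboxylated open chain. The second risk is poor facial selectivity at the radical carbon, which would give the C10 epimer. Fallback, setting out from 19: esterify with 2-mercaptopyridine N-oxide (DIC) to the N-acyloxypyridine-2-thione F1 and photolyse it with iodoform (Barton decarboxylative iodination) to the secondary iodide F2. Cyclise F2 with (Me3Si)3SiH and AIBN, added slowly to hot benzene, so that the radical meets very little hydrogen donor before it closes. This comes back to the route at 22.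

**Step 8.** Water may add too slowly at the alkyl-bearing furan carbon, so the furyl cation oligomerises, or the silylene may hydrolyse and a freed hydroxyl trap the cation. C5 also forms without control, so about half of the material is expected to be the unwanted epimer, and the C10 mixture will make the separation harder. Fallback, setting out from 14: lithiate and alkylate with ethyl iodide to the 2-ethyl-5-alkylfuran F3. Photo-oxygenate it (O2, rose bengal, light; then Me2S) to the cis-enedione F4. Close F4 by mild base (Et3N) intramolecular aldol; attack of the ethyl-ketone enolate on the other carbonyl should be preferred because the alternative puts the branched chain on the ring. This comes back at 17.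

**Step 9.** Ozone may also attack the enone alkene, or the tertiary allylic alcohol may be over-oxidised. Fallback, setting out from 17: dihydroxylate the vinyl group with catalytic OsO4 and N-methylmorpholine N-oxide to the diol F5, then cleave it with NaIO4. This comes back at 18, which is oxidised as before.

**Step 15.** Acylation of the hindered tertiary alcohol may be sluggish, and forcing it risks Michael addition or polymerisation at the methacrylate. Fallback, setting out from 24: silylate O8 selectively (TESCl, imidazole) to the triethylsilyl ether F6, and acetylate the tertiary alcohol under forcing conditions (Ac2O, DMAP, heat) to the silyl ether acetate F7. Remove the silyl group with HF·pyridine to the 8-hydroxy 11-acetate F8, and acylate O8 cold with methacryloyl chloride, Et3N and DMAP so that acetyl migration is forestalled. This comes back at 26.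

## Further compounds

F1 | step 11 | N-acyloxypyridine-2-thione (Barton ester) of 19 | CC(C[C@H]1O[Si](C(C)(C)C)(C(C)(C)C)OC(C)(C)[C@H]1C[C@@]1(O)C=CC(=O)[C@H]1C)C(=O)ON1C=CC=CC1=S
F2 | step 11 | secondary iodide (iodine in place of the carboxyl of 19) | CC(I)C[C@H]1O[Si](C(C)(C)C)(C(C)(C)C)OC(C)(C)[C@H]1C[C@@]1(O)C=CC(=O)[C@H]1C
F3 | step 8 | 2-ethyl-5-alkylfuran (5-ethyl derivative of 14) | C=CC(C)C[C@H]1O[Si](C(C)(C)C)(C(C)(C)C)OC(C)(C)[C@H]1Cc1ccc(CC)o1
F4 | step 8 | cis-enedione from F3 | C=CC(C)C[C@H]1O[Si](C(C)(C)C)(C(C)(C)C)OC(C)(C)[C@H]1CC(=O)/C=C\C(=O)CC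
F5 | step 9 | 1,2-diol from 17 | OCC(O)C(C)C[C@H]1O[Si](C(C)(C)C)(C(C)(C)C)OC(C)(C)[C@H]1C[C@@]1(O)C=CC(=O)[C@H]1C
F6 | step 15 | 8-O-triethylsilyl ether of 24 | CC[Si](CC)(CC)O[C@@H]1C[C@H](C)[C@H]2CC(=O)C(C)=C2C[C@@H]1C(C)(C)O
F7 | step 15 | 11-O-acetyl-8-O-triethylsilyl derivative of 24 | CC[Si](CC)(CC)O[C@@H]1C[C@H](C)[C@H]2CC(=O)C(C)=C2C[C@@H]1C(C)(C)OC(C)=O
F8 | step 15 | (1R,7S,8R,10S)-11-acetoxy-8-hydroxyguai-4-en-3-one | O[C@@H]1C[C@H](C)[C@H]2CC(=O)C(C)=C2C[C@@H]1C(C)(C)OC(C)=O
A1 | alternative 1 | 10-acetoxy hydroazulenone 8,11-carbonate | O=C1O[C@@H]2C[C@](C)(OC(C)=O)[C@H]3CC(=O)C(C)=C3C[C@@H]2C(C)(C)O1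
A2 | alternative 1 | eudesma-1,4-dien-3-one 8,11-carbonate (cross-conjugated cyclohexadienone) | O=C1O[C@@H]2C[C@]3(C)C=CC(=O)C(C)=C3C[C@@H]2C(C)(C)O1
A3 | alternative 2 | bicyclic silyl enol ether with C7 ester and C3 silyl ether | CC(C)(C)[Si](C)(C)OC1=C(C(=O)OC)CC2=C([C@@H](C)C1)C[C@@H](O[Si](C)(C)C(C)(C)C)[C@H]2C
A4 | alternative 2 | 1-ethylidene-2-methylenecyclopentane bearing the C3 silyl ether and C4 methyl | C/C=C1\C[C@@H](O[Si](C)(C)C(C)(C)C)[C@@H](C)C1=C
A5 | alternative 2 | methyl 3-[(tert-butyldimethylsilyl)oxy]-2-diazobut-3-enoate | C=C(O[Si](C)(C)C(C)(C)C)C(=[N+]=[N-])C(=O)OC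
A6 | alternative 3 | acetonide of (1R,7S,8R,10S)-8,11-dihydroxyguai-4-en-3-one | CC1(C)O[C@@H]2C[C@H](C)[C@H]3CC(=O)C(C)=C3C[C@@H]2C(C)(C)O1
A7 | alternative 3 | cycloheptenyl tertiary propargylic pivalate (C4 configuration left open) | C#CC(C)(OC(=O)C(C)(C)C)C1=C[C@@H](C)C[C@H]2OC(C)(C)OC(C)(C)[C@H]2C1
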